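**Retrosynthetic overview**
- (R)-β-Tocotrienol ⇐ its 6-O-tert-butyl ether. The benzene ring is bought; the dihydropyran ring is the only ring formed that stays in the target, and it is closed late (step 6) by Pd-catalysed aryl C8a–O1 bond formation from an (R)-tertiary alcohol, so the C2–O bond is never broken.
- The ArCH2CH2C(OH)(Me)R chain ⇐ C3–C4 bond between an aroyl anion equivalent (2-aryl-2-lithio-1,3-dithiane) and the CH2 of an (R)-2,2-disubstituted epoxide; the thioketal is then reduced to CH2.
- (R)-Epoxide ⇐ all-E farnesylacetone by catalytic asymmetric Corey–Chaykovsky methylenation, which sets the only stereocentre.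
- Aryl dithiane ⇐ symmetric 1,4-dichloro-2,5-dimethylbenzene (ortho-lithiation/formylation, thioacetalisation); one Cl becomes the ring oxygen, the other the phenol OH.

Assumption: all-E farnesylacetone is bought as a single isomer, and the (R)-BINOL-derived LLB catalyst is taken to give the (R)-epoxide (if the sense of induction is the reverse, (S)-BINOL is used and nothing else changes).

**Step 1**
Reactants: 1 (5E,9E)-6,10,14-trimethylpentadeca-5,9,13-trien-2-one [(E,E)-farnesylacetone]
Product: 2 (2R)-2-methyl-2-[(3E,7E)-4,8,12-trimethyltrideca-3,7,11-trien-1-yl]oxirane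
Conditions: Me3S(O)I, NaH, THF (ylide, 1.2 equiv); then 1, (R)-LLB [La–Li3–tris((R)-binaphthoxide)] (5 mol%), (2,4,6-(MeO)3C6H2)3P=O (5 mol%), 5 Å MS, THF, rt
Reagents that add atoms: trimethylsulfoxonium iodide, C[S+](C)(C)=O.[I-]
Why: Catalytic asymmetric Corey–Chaykovsky epoxidation, in which the chiral La/Li/binaphthoxide Lewis-acid–Brønsted-base catalyst (with the phosphine oxide additive) binds the methyl ketone and the ylide and delivers CH2 to one carbonyl face, creating the target's only stereocentre as (R) (methyl ketones typically 90–96% ee), while the isolated trisubstituted alkenes do not react with the sulfoxonium ylide.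

**Step 2**
Reactants: 3 1,4-dichloro-2,5-dimethylbenzene
Product: 5 2,5-dichloro-3,6-dimethylbenzaldehyde, via aryllithium 4 (not isolated)
Conditions: s-BuLi (1.1 equiv), TMEDA, THF, −78 °C, 1 h; DMF, −78 → 0 °C; H2O
Reagents that add atoms: N,N-dimethylformamide, CN(C)C=O
Why: Directed ortho-lithiation beside chlorine followed by formylation with DMF, where the two ring C–H bonds of 3 are equivalent so only one aldehyde can form, and at −78 °C the ortho-chloroaryllithium does not lose LiCl to an aryne.

**Step 3**
Reactants: 5 2,5-dichloro-3,6-dimethylbenzaldehyde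
Product: 6 2-(2,5-dichloro-3,6-dimethylphenyl)-1,3-dithiane
Conditions: HS(CH2)3SH (1.2 equiv), BF3·OEt2 (0.3 equiv), CH2Cl2, 0 °C → rt
Reagents that add atoms: propane-1,3-dithiol, SCCCS
Why: Lewis-acid-catalysed thioacetalisation turns the formyl group into a 1,3-dithiane whose C2–H can be lithiated (preparation for Corey–Seebach chemistry).

**Step 4 (key step)**
Reactants: 6 2-(2,5-dichloro-3,6-dimethylphenyl)-1,3-dithiane; 2 (2R)-2-methyl-2-[(3E,7E)-4,8,12-trimethyltrideca-3,7,11-trien-1-yl]oxirane
Product: 8 (2R,5E,9E)-1-[2-(2,5-dichloro-3,6-dimethylphenyl)-1,3-dithian-2-yl]-2,6,10,14-tetramethylpentadeca-5,9,13-trien-2-ol, via 2-aryl-2-lithio-1,3-dithiane 7 (not isolated)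
Conditions: 6 (1.3 equiv), n-BuLi (1.25 equiv), THF, −30 °C, 1 h; DMPU, then 2, −30 °C → rt, 12 h; H2O
Reagents that add atoms: none
Why: Corey–Seebach umpolung, in which the 2-lithio-1,3-dithiane is an aroyl anion equivalent whose masked carbonyl carbon attacks the unsubstituted CH2 of the epoxide (SN2), so two carbons that are both electrophilic in their parent aldehyde and epoxide forms are joined (C4–C3 of the future chroman), the quaternary (R) carbon is not a reacting centre and is carried over unchanged, and n-BuLi does not exchange aryl chlorides at this temperature.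

**Step 5**
Reactants: 8 (2R,5E,9E)-1-[2-(2,5-dichloro-3,6-dimethylphenyl)-1,3-dithian-2-yl]-2,6,10,14-tetramethylpentadeca-5,9,13-trien-2-ol
Product: 9 (3R,6E,10E)-1-(2,5-dichloro-3,6-dimethylphenyl)-3,7,11,15-tetramethylhexadeca-6,10,14-trien-3-ol
Conditions: Bu3SnH (4–5 equiv), AIBN (0.2 equiv, in portions), degassed toluene, 90 °C; KF/silica work-up
Reagents that add atoms: none
Why: Radical-chain desulfurisation, in which Bu3Sn• attacks sulfur and each benzylic C–S bond breaks to a benzylic radical that takes H from Bu3SnH, so the thioketal carbon ends as CH2 while the aryl C–Cl bonds, the tertiary alcohol and the trisubstituted alkenes are inert and the stereocentre is not involved.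

**Step 6**
Reactants: 9 (3R,6E,10E)-1-(2,5-dichloro-3,6-dimethylphenyl)-3,7,11,15-tetramethylhexadeca-6,10,14-trien-3-ol
Product: 11 (2R)-6-tert-butoxy-2,5,8-trimethyl-2-[(3E,7E)-4,8,12-trimethyltrideca-3,7,11-trien-1-yl]chromane, via open-chain aryl tert-butyl ether 10 (not isolated)
Conditions: Pd(OAc)2 (5 mol%), rac-2-(di-tert-butylphosphino)-1,1′-binaphthyl (7 mol%), NaOt-Bu (3 equiv), toluene (0.05 M), 100 °C
Reagents that add atoms: sodium tert-butoxide, CC(C)(C)[O-].[Na+]
Why: Proposed new method: two Buchwald-type Pd-catalysed C–O couplings run in one pot with the same bulky di-tert-butylbiarylphosphine and NaOt-Bu, in which the less hindered C–Cl (one ortho substituent) is turned over by tert-butoxide to the aryl tert-butyl ether (closest known reaction: Pd-catalysed tert-butoxylation of unactivated aryl chlorides), which keeps Pd from resting unproductively at that position, and the di-ortho-substituted C–Cl, where intermolecular attack by tert-butoxide is slow, is closed by the tethered tertiary alkoxide to the six-membered ring (closest known reaction: Pd-catalysed intramolecular etherification of tertiary alcohols to 2,2-dialkylchromans) by reductive elimination at the aryl carbon, so the C2–O bond is never broken and (R) is retained, and neither alkoxide has a hydrogen on its carbinol carbon that could reduce the aryl chloride.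

**Step 7**
Reactants: 11 (2R)-6-tert-butoxy-2,5,8-trimethyl-2-[(3E,7E)-4,8,12-trimethyltrideca-3,7,11-trien-1-yl]chromane
Product: 12 (2R)-2,5,8-trimethyl-2-[(3E,7E)-4,8,12-trimethyltrideca-3,7,11-trien-1-yl]chroman-6-ol [(R)-β-tocotrienol, CID5282348]
Conditions: TFA (10 equiv), CH2Cl2, 0 °C, 15–30 min; aq. NaHCO3; under argon
Reagents that add atoms: none
Why: Acidolysis (E1) of the aryl tert-butyl ether, in which the very electron-rich aryl ether loses the tert-butyl cation as isobutene within minutes at 0 °C, conditions under which the chroman ring ether, the stereocentre and the trisubstituted alkenes survive.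

**Compound list**
1 | (5E,9E)-6,10,14-trimethylpentadeca-5,9,13-trien-2-one | CC(C)=CCC/C(C)=C/CC/C(C)=C/CCC(C)=O | starting material
2 | (2R)-2-methyl-2-[(3E,7E)-4,8,12-trimethyltrideca-3,7,11-trien-1-yl]oxirane | CC(C)=CCC/C(C)=C/CC/C(C)=C/CC[C@]1(C)CO1 | intermediate
3 | 1,4-dichloro-2,5-dimethylbenzene | Cc1cc(Cl)c(C)cc1Cl | starting material
4 | (2,5-dichloro-3,6-dimethylphenyl)lithium | [Li]c1c(Cl)c(C)cc(Cl)c1C | intermediate
5 | 2,5-dichloro-3,6-dimethylbenzaldehyde | O=Cc1c(Cl)c(C)cc(Cl)c1C | intermediate
6 | 2-(2,5-dichloro-3,6-dimethylphenyl)-1,3-dithiane | C1CSC(SC1)c1c(Cl)c(C)cc(Cl)c1C | intermediate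
7 | 2-(2,5-dichloro-3,6-dimethylphenyl)-2-lithio-1,3-dithiane | [Li]C1(SCCCS1)c1c(Cl)c(C)cc(Cl)c1C | intermediate
8 | (2R,5E,9E)-1-[2-(2,5-dichloro-3,6-dimethylphenyl)-1,3-dithian-2-yl]-2,6,10,14-tetramethylpentadeca-5,9,13-trien-2-ol | CC(C)=CCC/C(C)=C/CC/C(C)=C/CC[C@@](C)(O)CC1(SCCCS1)c1c(Cl)c(C)cc(Cl)c1C | intermediate
9 | (3R,6E,10E)-1-(2,5-dichloro-3,6-dimethylphenyl)-3,7,11,15-tetramethylhexadeca-6,10,14-trien-3-ol | CC(C)=CCC/C(C)=C/CC/C(C)=C/CC[C@@](C)(O)CCc1c(Cl)c(C)cc(Cl)c1C | intermediate
10 | (3R,6E,10E)-1-(5-tert-butoxy-2-chloro-3,6-dimethylphenyl)-3,7,11,15-tetramethylhexadeca-6,10,14-trien-3-ol | CC(C)=CCC/C(C)=C/CC/C(C)=C/CC[C@@](C)(O)CCc1c(Cl)c(C)cc(OC(C)(C)C)c1C | intermediate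
11 | (2R)-6-tert-butoxy-2,5,8-trimethyl-2-[(3E,7E)-4,8,12-trimethyltrideca-3,7,11-trien-1-yl]chromane | CC(C)=CCC/C(C)=C/CC/C(C)=C/CC[C@]1(C)CCc2c(C)c(OC(C)(C)C)cc(C)c2O1 | intermediate
12 | (2R)-2,5,8-trimethyl-2-[(3E,7E)-4,8,12-trimethyltrideca-3,7,11-trien-1-yl]chroman-6-ol | CC(C)=CCC/C(C)=C/CC/C(C)=C/CC[C@]1(C)CCc2c(C)c(O)cc(C)c2O1 | target

**Step count and risks**
Total steps: 7. Longest linear sequence: 6 (3 → 12, steps 2–7); the epoxide branch (step 1) joins at step 4. The enantiomeric purity is fixed in step 1 and is not upgraded later (all intermediates are oils), so it should be checked by chiral HPLC at 9.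

Most likely to fail:

Step 4. The dithianyl anion carries a 2,6-disubstituted aryl group and must attack a CH2 next to a fully substituted carbon, so the opening may be slow or lose to proton transfer. The fallback sets out from aldehyde 5 (with epoxide 2) and comes back to the route at 9. It gives up the dithiane as carbanion carrier and makes the same bond with a benzylic organometallic. Aldehyde 5 is reduced with NaBH4 (MeOH, 0 °C) to (2,5-dichloro-3,6-dimethylphenyl)methanol F1, which SOCl2 (CH2Cl2, cat. DMF) converts into 2,5-dichloro-3,6-dimethylbenzyl chloride F2. Slow addition to Mg in Et2O gives (2,5-dichloro-3,6-dimethylbenzyl)magnesium chloride F3, which opens epoxide 2 under CuI catalysis (10 mol%, THF, −30 → 0 °C), again at the CH2 terminus. This gives 9 directly with the (R) centre intact, and steps 3 and 5 fall away.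

Step 5. Complete reduction of a 1,3-dithiane by tin hydride needs both C–S bonds to break, and the benzylic radical or stannyl radicals could touch the triene (cyclisation, E/Z drift). The fallback sets out from 8 and comes back at 11. The thioketal is kept through the ring construction: 8 is submitted to the step 6 conditions to give (2R)-6-tert-butoxy-2,5,8-trimethyl-2-[(3E,7E)-4,8,12-trimethyltrideca-3,7,11-trien-1-yl]spiro[chromane-4,2'-[1,3]dithiane] F4. As no C–Cl bond is left, deactivated W-2 Raney nickel (EtOH, rt) can then cut the two benzylic C–S bonds and deliver 11.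

Step 6. The two couplings must each occur at the right chlorine: tert-butoxide could also attack the hindered position, or the ring closure could be slow. The fallback sets out from 9 and comes back at 12. It separates the two C–O bond formations and drops the tert-butyl ether. A copper-catalysed Ullmann-type closure (CuI, oxalamide ligand, K3PO4, 120 °C), in which the copper alkoxide can only reach the neighbouring C–Cl, gives (2R)-6-chloro-2,5,8-trimethyl-2-[(3E,7E)-4,8,12-trimethyltrideca-3,7,11-trien-1-yl]chromane F5. Pd-catalysed hydroxylation (Pd2(dba)3, t-BuXPhos, KOH, dioxane/H2O, 100 °C, then acidification) then turns the remaining C–Cl into the phenol 12, so step 7 is not needed.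

**Further compounds**
F1 | step 4 | (2,5-dichloro-3,6-dimethylphenyl)methanol | OCc1c(Cl)c(C)cc(Cl)c1C
F2 | step 4 | 2,5-dichloro-3,6-dimethylbenzyl chloride | ClCc1c(Cl)c(C)cc(Cl)c1C
F3 | step 4 | (2,5-dichloro-3,6-dimethylbenzyl)magnesium chloride | Cl[Mg]Cc1c(Cl)c(C)cc(Cl)c1C
F4 | step 5 | (2R)-6-tert-butoxy-2,5,8-trimethyl-2-[(3E,7E)-4,8,12-trimethyltrideca-3,7,11-trien-1-yl]spiro[chromane-4,2'-[1,3]dithiane] | CC(C)=CCC/C(C)=C/CC/C(C)=C/CC[C@]1(C)CC2(SCCCS2)c2c(C)c(OC(C)(C)C)cc(C)c2O1
F5 | step 6 | (2R)-6-chloro-2,5,8-trimethyl-2-[(3E,7E)-4,8,12-trimethyltrideca-3,7,11-trien-1-yl]chromane | CC(C)=CCC/C(C)=C/CC/C(C)=C/CC[C@]1(C)CCc2c(C)c(Cl)cc(C)c2O1
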